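**Retrosynthetic overview**

1. Core numbering used throughout (bicyclo[3.2.1]octane, counted from the allyl bridgehead): C1 (allyl), C2=C3(OMe), C4 (OAc), C5 (OMe bridgehead), C6 (aryl), C7 (methyl), C8 (ketone).
2. The strategy rests on the five-membered ring C1–C8–C5–C6–C7: a cyclopentanone with C8 between C1 and C5, trans aryl (C6) and methyl (C7) on the β-carbons, and a methoxy on C5. A conrotatory Nazarov closure of an α-methoxy, α'-alkoxycarbonyl divinyl ketone gives this pattern if the oxyallyl cation is reduced at C5 (C6–C7 bond, first ring).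
3. The second ring (C1–C2–C3–C4–C5–C8) is closed by a lithium-chelated aldol of the C5 enolate onto a C4 aldehyde. C3 is carried as a dimethyl ketal and the C2=C3 enol ether is made afterwards inside the ring, because an acyclic C1–CH=C(OMe)–CHO would need the formyl group cis to C1, its less stable geometry.
4. C1 becomes quaternary by alkylation with 2-methoxyallyl bromide (C2–C3–C4 unit) followed by Tsuji decarboxylative allylation; the ester of the Nazarov substrate is therefore an allyl ester. The dienone comes from allyl 4-methoxyacetoacetate by γ-aldol condensation with veratraldehyde and Knoevenagel condensation with acetaldehyde.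
5. Ring order: cyclopentanone (step 5), six-membered ring (step 11), then enol ether (step 12) and acetate (step 13).

Key step: step 5

Remark: C5 in compounds 10 and 13–17 is drawn as hydride delivery anti to the C6 aryl should leave it (methoxy cis to aryl); this centre is epimerisable and becomes a planar enolate in step 11, so its configuration in these intermediates does not affect the target.
Remark: which antipode of the ligand gives the (6S,7R) series cannot be predicted with certainty; (S,S)-t-Bu-box, 2,2'-(propane-2,2-diyl)bis[(4S)-4-tert-butyl-4,5-dihydrooxazole], is written, and the (R,R) ligand is to be used if the first run shows the opposite sense.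

**Route**

Step 1
Reactants: 1 methyl 4-methoxyacetoacetate; 2 allyl alcohol
Product: 3 allyl 4-methoxy-3-oxobutanoate
Conditions: allyl alcohol (5 equiv), DMAP (0.2 equiv), toluene, reflux, MeOH distilled off
Reagents that add atoms: none
Why: DMAP-catalysed transesterification of an enolisable β-keto ester, driven by removal of methanol, installs the allyl ester that later supplies the C1 allyl group; no stereocentre is involved.

Step 2
Reactants: 3 allyl 4-methoxy-3-oxobutanoate; 4 veratraldehyde
Product: 5 allyl 5-(3,4-dimethoxyphenyl)-5-hydroxy-4-methoxy-3-oxopentanoate (mixture of diastereomers)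
Conditions: LiN(i-Pr)2 (2.2 equiv), THF, −78 to −20 °C; 4, −78 °C; AcOH quench
Reagents that add atoms: none
Why: Two equivalents of amide base give the 2,4-dianion of the β-keto ester, which reacts with the aldehyde at its last-formed and more nucleophilic carbanion, the methoxy-bearing C4 (γ-aldol addition of an acetoacetate dianion); the two new stereocentres are left unassigned because step 3 removes both.

Step 3
Reactants: 5 aldol adduct
Product: 6 allyl (4Z)-5-(3,4-dimethoxyphenyl)-4-methoxy-3-oxopent-4-enoate
Conditions: TsOH·H2O (5 mol%), toluene, 4 Å MS, 60 °C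
Reagents that add atoms: none
Why: Acid-catalysed aldol dehydration through the benzylic cation stabilised by the para-methoxy group gives the conjugated enone under equilibrating conditions, hence as the more stable Z isomer with aryl trans to the acyl group, which is the geometry the cyclisation needs.

Step 4
Reactants: 6 enone β-keto ester; 7 acetaldehyde
Product: 8 allyl (2Z)-2-[(2Z)-3-(3,4-dimethoxyphenyl)-2-methoxyprop-2-enoyl]but-2-enoate
Conditions: MeCHO (5 equiv), piperidine (10 mol%), AcOH (10 mol%), 4 Å MS, CH2Cl2, 0 °C
Reagents that add atoms: none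
Why: Knoevenagel condensation at the doubly activated C2 methylene under piperidinium acetate catalysis gives the ethylidene β-keto ester, drawn with methyl cis to the ester; a geometric isomer at this bond should do no harm, since alkylidene β-keto esters are expected to equilibrate on the Lewis acid of step 5 before they cyclise.

Step 5
Reactants: 8 dienone
Product: 10 allyl (1S,3R,4S,5R)-4-(3,4-dimethoxyphenyl)-3-methoxy-5-methyl-2-oxocyclopentane-1-carboxylate, via silyl enol ether 9 (not isolated)
Conditions: Cu(OTf)2 (10 mol%), (S,S)-t-Bu-box (11 mol%), Et3SiH (2 equiv), CH2Cl2, 0 °C to rt; then 1 M HCl, THF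
Reagents that add atoms: none
Why: Proposed new method: Chelation of the ketone and ester carbonyls of 8 to the chiral Cu(OTf)2–bis(oxazoline) complex gives a pentadienyl cation polarised between the electron-rich methoxy/aryl vinyl arm (nucleophilic C6) and the electron-poor alkylidene arm (electrophilic C7), and thermal conrotatory 4π electrocyclisation forms C6–C7 and closes the five-membered ring C1–C8–C5–C6–C7. The closest known reaction types are the catalytic asymmetric Nazarov cyclisation of alkylidene β-keto esters on divalent copper–oxazoline complexes and the silane-interrupted (reductive) Nazarov reaction, which have not been run together in one catalytic step. C6 and C7 are set trans because aryl and methyl both sit on the outside of the U-shaped cation, and the direction of conrotation, hence the absolute configuration, is imposed by the C2-symmetric ligand on the chelate. The oxyallyl cation is localised as a methoxy oxocarbenium ion at C5 with the copper enolate at C1, so triethylsilane, which reduces oxocarbenium ions but not the bound dienone, should deliver hydride to C5 from the face opposite the C6 aryl faster than the C6 proton is lost. That is the selectivity the step needs, because loss of the C6 proton would erase C6, and the C5 methoxy group is what secures it. Silyl transfer to the enolate oxygen frees the copper, and hydrolysis of 9 on work-up gives the β-keto ester with the ester trans to the C7 methyl.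

Step 6
Reactants: 11 1-bromo-2,2-dimethoxypropane
Product: 12 3-bromo-2-methoxyprop-1-ene (2-methoxyallyl bromide)
Conditions: i-Pr2NEt·TsOH (2 mol%), neat, 150 °C, MeOH distilled off; distillation
Reagents that add atoms: none
Why: Acid-salt-catalysed thermal loss of methanol from the dimethyl ketal towards the methyl group (ketal-to-enol-ether elimination) gives the allylic bromide; any 1-bromo-2-methoxypropene formed alongside is a vinylic bromide that cannot alkylate in step 7 and is removed there.

Step 7
Reactants: 10 cyclopentanone β-keto ester; 12 2-methoxyallyl bromide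
Product: 13 allyl (1R,3R,4S,5R)-4-(3,4-dimethoxyphenyl)-3-methoxy-1-(2-methoxyprop-2-en-1-yl)-5-methyl-2-oxocyclopentane-1-carboxylate
Conditions: K2CO3 (2 equiv), acetone, 50 °C
Reagents that add atoms: none
Why: C-Alkylation of the β-keto ester enolate with a reactive allylic bromide (SN2) forms the C1–C2 bond and brings in C2, C3 with its methoxy group and C4; the electrophile should enter anti to the C7 methyl, but this is not relied on because C1 becomes a planar enolate again in step 8.

Step 8
Reactants: 13 quaternary allyl β-keto ester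
Product: 14 (2R,3R,4S,5R)-2-allyl-4-(3,4-dimethoxyphenyl)-5-methoxy-2-(2-methoxyprop-2-en-1-yl)-3-methylcyclopentan-1-one
Conditions: Pd(PPh3)4 (5 mol%), THF, 25 °C
Reagents that add atoms: none
Why: Tsuji decarboxylative allylation: zerovalent palladium ionises the allyl ester, loss of CO2 leaves the enolate specifically at C1, and the allyl group on palladium is delivered to the enolate face opposite the adjacent C7 methyl, which sets the quaternary C1 with allyl trans and the methoxyallyl arm cis to that methyl whichever C1 epimer of 13 is used.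

Step 9
Reactants: 14 enol ether ketone
Product: 16 (2R,3R,4S,5R)-2-allyl-4-(3,4-dimethoxyphenyl)-2-(3-hydroxy-2,2-dimethoxypropyl)-5-methoxy-3-methylcyclopentan-1-one, via methoxyoxirane 15 (not isolated)
Conditions: mCPBA (1.1 equiv), NaHCO3, MeOH, −20 to 0 °C
Reagents that add atoms: mCPBA O=C(OO)c1cccc(Cl)c1; methanol CO
Why: Epoxidation of the electron-rich enol ether, far faster than that of the monosubstituted allyl alkene, followed by methanolysis of the 2-methoxyoxirane at its acetal carbon gives the α-hydroxy dimethyl ketal, which puts C3 at the ketone and C4 at the alcohol oxidation level; the oxirane stereocentre disappears in the ketal.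

Step 10
Reactants: 16 hydroxy ketal
Product: 17 3-[(1R,2R,3S,4R)-1-allyl-3-(3,4-dimethoxyphenyl)-4-methoxy-2-methyl-5-oxocyclopentyl]-2,2-dimethoxypropanal
Conditions: Dess–Martin periodinane (1.3 equiv), NaHCO3, CH2Cl2, 0 °C to rt
Reagents that add atoms: none
Why: Dess–Martin oxidation of the primary alcohol under buffered, non-acidic conditions gives the non-enolisable α,α-dimethoxy aldehyde without touching the ketal, the alkene or the ketone.

Step 11
Reactants: 17 keto aldehyde
Product: 18 (1R,4R,5S,6S,7R)-1-allyl-6-(3,4-dimethoxyphenyl)-4-hydroxy-3,3,5-trimethoxy-7-methylbicyclo[3.2.1]octan-8-one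
Conditions: LiN(SiMe3)2 (1.1 equiv), THF, −78 °C; AcOH quench at −78 °C
Reagents that add atoms: none
Why: Intramolecular aldol addition closes the six-membered ring C1–C2–C3–C4–C5–C8: C5 is the only enolisable position, its lithium enolate can reach the aldehyde only on the ring face that carries the side chain (cis to the C7 methyl), which fixes C5, and lithium bridging of the enolate and aldehyde oxygens in a closed transition state places the C4 oxygen syn to the C8 carbonyl, which sets C4.

Step 12
Reactants: 18 bicyclic hydroxy ketal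
Product: 21 (1S,4S,5S,6S,7R)-1-allyl-6-(3,4-dimethoxyphenyl)-4-hydroxy-3,5-dimethoxy-7-methylbicyclo[3.2.1]oct-2-en-8-one, via silyl ether ketal 19 (not isolated), via silyl ether enol ether 20 (not isolated)
Conditions: TMSOTf (3 equiv), i-Pr2NEt (4 equiv), CH2Cl2, −20 to 0 °C; then Bu4NF, AcOH (1:1), THF, 0 °C
Reagents that add atoms: none
Why: The silyl triflate first caps the C4 hydroxyl and then ionises the ketal to the C3 oxocarbenium ion, from which the amine removes the pseudo-axial C2 proton (the C4 hydrogen is pseudo-equatorial, more hindered and poorly aligned), so the enol ether forms between C2 and C3 with the only geometry the ring allows (silyl triflate–amine ketal-to-enol-ether elimination); buffered fluoride then frees the C4 hydroxyl.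

Step 13
Reactants: 21 hydroxy enol ether
Product: 22 (1S,4S,5S,6S,7R)-1-allyl-6-(3,4-dimethoxyphenyl)-3,5-dimethoxy-7-methyl-8-oxobicyclo[3.2.1]oct-2-en-4-yl acetate
Conditions: Ac2O, pyridine, DMAP (cat.), CH2Cl2, rt
Reagents that add atoms: acetic anhydride CC(=O)OC(C)=O
Why: DMAP-catalysed acetylation of the secondary alcohol under mild base leaves the enol ether and the ketone untouched and affects no stereocentre.

**Compound list**

1 | methyl 4-methoxy-3-oxobutanoate (methyl 4-methoxyacetoacetate) | COCC(=O)CC(=O)OC | starting material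
2 | prop-2-en-1-ol (allyl alcohol) | C=CCO | starting material
3 | allyl 4-methoxy-3-oxobutanoate | COCC(=O)CC(=O)OCC=C | intermediate
4 | 3,4-dimethoxybenzaldehyde (veratraldehyde) | COc1ccc(C=O)cc1OC | starting material
5 | allyl 5-(3,4-dimethoxyphenyl)-5-hydroxy-4-methoxy-3-oxopentanoate, mixture of diastereomers | C=CCOC(=O)CC(=O)C(OC)C(O)c1ccc(OC)c(OC)c1 | intermediate
6 | allyl (4Z)-5-(3,4-dimethoxyphenyl)-4-methoxy-3-oxopent-4-enoate | C=CCOC(=O)CC(=O)/C(OC)=C/c1ccc(OC)c(OC)c1 | intermediate
7 | acetaldehyde | CC=O | starting material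
8 | allyl (2Z)-2-[(2Z)-3-(3,4-dimethoxyphenyl)-2-methoxyprop-2-enoyl]but-2-enoate | C/C=C(\C(=O)OCC=C)C(=O)/C(OC)=C/c1ccc(OC)c(OC)c1 | intermediate
9 | allyl (3R,4S,5R)-4-(3,4-dimethoxyphenyl)-3-methoxy-5-methyl-2-(triethylsilyloxy)cyclopent-1-ene-1-carboxylate | C=CCOC(=O)C1=C(O[Si](CC)(CC)CC)[C@H](OC)[C@H](c2ccc(OC)c(OC)c2)[C@H]1C | intermediate (not isolated)
10 | allyl (1S,3R,4S,5R)-4-(3,4-dimethoxyphenyl)-3-methoxy-5-methyl-2-oxocyclopentane-1-carboxylate | C=CCOC(=O)[C@@H]1C(=O)[C@H](OC)[C@H](c2ccc(OC)c(OC)c2)[C@H]1C | intermediate
11 | 1-bromo-2,2-dimethoxypropane | CC(OC)(OC)CBr | starting material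
12 | 3-bromo-2-methoxyprop-1-ene (2-methoxyallyl bromide) | C=C(OC)CBr | intermediate
13 | allyl (1R,3R,4S,5R)-4-(3,4-dimethoxyphenyl)-3-methoxy-1-(2-methoxyprop-2-en-1-yl)-5-methyl-2-oxocyclopentane-1-carboxylate | C=CCOC(=O)[C@@]1(CC(OC)=C)C(=O)[C@H](OC)[C@H](c2ccc(OC)c(OC)c2)[C@H]1C | intermediate
14 | (2R,3R,4S,5R)-2-allyl-4-(3,4-dimethoxyphenyl)-5-methoxy-2-(2-methoxyprop-2-en-1-yl)-3-methylcyclopentan-1-one | C=CC[C@]1(CC(OC)=C)C(=O)[C@H](OC)[C@H](c2ccc(OC)c(OC)c2)[C@H]1C | intermediate
15 | (2R,3R,4S,5R)-2-allyl-4-(3,4-dimethoxyphenyl)-5-methoxy-2-[(2-methoxyoxiran-2-yl)methyl]-3-methylcyclopentan-1-one, both oxirane epimers | C=CC[C@]1(CC3(OC)CO3)C(=O)[C@H](OC)[C@H](c2ccc(OC)c(OC)c2)[C@H]1C | intermediate (not isolated)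
16 | (2R,3R,4S,5R)-2-allyl-4-(3,4-dimethoxyphenyl)-2-(3-hydroxy-2,2-dimethoxypropyl)-5-methoxy-3-methylcyclopentan-1-one | C=CC[C@]1(CC(OC)(OC)CO)C(=O)[C@H](OC)[C@H](c2ccc(OC)c(OC)c2)[C@H]1C | intermediate
17 | 3-[(1R,2R,3S,4R)-1-allyl-3-(3,4-dimethoxyphenyl)-4-methoxy-2-methyl-5-oxocyclopentyl]-2,2-dimethoxypropanal | C=CC[C@]1(CC(OC)(OC)C=O)C(=O)[C@H](OC)[C@H](c2ccc(OC)c(OC)c2)[C@H]1C | intermediate
18 | (1R,4R,5S,6S,7R)-1-allyl-6-(3,4-dimethoxyphenyl)-4-hydroxy-3,3,5-trimethoxy-7-methylbicyclo[3.2.1]octan-8-one | C=CC[C@]12CC(OC)(OC)[C@H](O)[C@](OC)(C1=O)[C@H](c1ccc(OC)c(OC)c1)[C@H]2C | intermediate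
19 | (1R,4R,5S,6S,7R)-1-allyl-6-(3,4-dimethoxyphenyl)-3,3,5-trimethoxy-7-methyl-4-(trimethylsilyloxy)bicyclo[3.2.1]octan-8-one | C=CC[C@]12CC(OC)(OC)[C@H](O[Si](C)(C)C)[C@](OC)(C1=O)[C@H](c1ccc(OC)c(OC)c1)[C@H]2C | intermediate (not isolated)
20 | (1S,4S,5S,6S,7R)-1-allyl-6-(3,4-dimethoxyphenyl)-3,5-dimethoxy-7-methyl-4-(trimethylsilyloxy)bicyclo[3.2.1]oct-2-en-8-one | C=CC[C@]12C=C(OC)[C@H](O[Si](C)(C)C)[C@](OC)(C1=O)[C@H](c1ccc(OC)c(OC)c1)[C@H]2C | intermediate (not isolated)
21 | (1S,4S,5S,6S,7R)-1-allyl-6-(3,4-dimethoxyphenyl)-4-hydroxy-3,5-dimethoxy-7-methylbicyclo[3.2.1]oct-2-en-8-one | C=CC[C@]12C=C(OC)[C@H](O)[C@](OC)(C1=O)[C@H](c1ccc(OC)c(OC)c1)[C@H]2C | intermediate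
22 | (1S,4S,5S,6S,7R)-1-allyl-6-(3,4-dimethoxyphenyl)-3,5-dimethoxy-7-methyl-8-oxobicyclo[3.2.1]oct-2-en-4-yl acetate (CNP0221003.1) | C=CC[C@]12C=C(OC)[C@H](OC(C)=O)[C@](OC)(C1=O)[C@H](c1ccc(OC)c(OC)c1)[C@H]2C | target

**Step count and risks**

Total step count: 13. Longest linear sequence: 12 (steps 1–5 and 7–13; step 6 is a one-step side branch).

Steps most likely to fail:

1. Step 5 (proposed new method). What may go wrong:
   - loss of the C6 proton from the oxyallyl cation may outrun hydride capture, which erases the C6 stereocentre;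
   - the silyl triflate released during turnover may act as an achiral Lewis acid and erode the enantiomeric purity;
   - the silane may reduce the copper salt and stop the catalysis.

   Fallback, known chemistry: setting out from 8, the stoichiometric reductive Nazarov reaction (BF3·OEt2, Et3SiH in excess, CH2Cl2, −78 to 0 °C) should give the same trans-C6/C7 cyclopentanone without absolute control, that is 10 together with its enantiomer allyl (1R,3S,4R,5S)-4-(3,4-dimethoxyphenyl)-3-methoxy-5-methyl-2-oxocyclopentane-1-carboxylate F1. Preparative HPLC on a chiral stationary phase separates the two, and the route is rejoined at 10.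

2. Step 11. What may go wrong:
   - the aldol is reversible, and the crowded C3 ketal (one methoxy group pushed towards the C6–C7 bridge, or the ring forced into a boat) may shift the equilibrium back to the open keto aldehyde;
   - loss of the lithium chelate would give poor facial selectivity at the aldehyde and thus the wrong C4 epimer.

   Fallback: setting out from 17, the ketal is turned into the enol ether before ring closure (TMSOTf, i-Pr2NEt, CH2Cl2), which should give (2E)-3-[(1S,2R,3S,4R)-1-allyl-3-(3,4-dimethoxyphenyl)-4-methoxy-2-methyl-5-oxocyclopentyl]-2-methoxyprop-2-enal F2, whose formyl group is cis to the ring carbon, together with its (2Z)-isomer F3. F3 cannot cyclise; it is separated and returned to the E/Z mixture by sensitised irradiation. F2, treated with LiN(SiMe3)2 in THF at −78 °C, should close by the same chelated aldol onto a now planar, unstrained C3 and give 21 directly, so the route is rejoined at 21 and step 12 is skipped.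

3. Step 12. What may go wrong:
   - ionisation of the hindered ketal may be slow;
   - deprotonation may occur at C4 instead of C2;
   - the oxocarbenium ion may be hydrolysed to the C3 ketone on work-up;
   - retro-aldol opening may occur during the fluoride treatment.

   Fallback: setting out from 18, the hydroxyl is acetylated first (Ac2O, DMAP, pyridine) to give (1R,4R,5S,6S,7R)-1-allyl-6-(3,4-dimethoxyphenyl)-3,3,5-trimethoxy-7-methyl-8-oxobicyclo[3.2.1]octan-4-yl acetate F4. Methanol is then removed thermally with an acid-salt catalyst (i-Pr2NEt·TsOH, toluene, reflux, methanol taken out over 4 Å sieves), the same ketal pyrolysis as in step 6, with no silyl reagent and no deprotection. This should give 22 directly, so the route is rejoined at the target 22.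

Further compounds
F1 | step 5 | allyl (1R,3S,4R,5S)-4-(3,4-dimethoxyphenyl)-3-methoxy-5-methyl-2-oxocyclopentane-1-carboxylate (enantiomer of 10) | C=CCOC(=O)[C@H]1C(=O)[C@@H](OC)[C@@H](c2ccc(OC)c(OC)c2)[C@@H]1C
F2 | step 11 | (2E)-3-[(1S,2R,3S,4R)-1-allyl-3-(3,4-dimethoxyphenyl)-4-methoxy-2-methyl-5-oxocyclopentyl]-2-methoxyprop-2-enal | C=CC[C@]1(/C=C(/OC)C=O)C(=O)[C@H](OC)[C@H](c2ccc(OC)c(OC)c2)[C@H]1C
F3 | step 11 | (2Z)-3-[(1S,2R,3S,4R)-1-allyl-3-(3,4-dimethoxyphenyl)-4-methoxy-2-methyl-5-oxocyclopentyl]-2-methoxyprop-2-enal | C=CC[C@]1(/C=C(\OC)C=O)C(=O)[C@H](OC)[C@H](c2ccc(OC)c(OC)c2)[C@H]1C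
F4 | step 12 | (1R,4R,5S,6S,7R)-1-allyl-6-(3,4-dimethoxyphenyl)-3,3,5-trimethoxy-7-methyl-8-oxobicyclo[3.2.1]octan-4-yl acetate | C=CC[C@]12CC(OC)(OC)[C@H](OC(C)=O)[C@](OC)(C1=O)[C@H](c1ccc(OC)c(OC)c1)[C@H]2C
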